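The upper unit's ring C is opened at C4–C4a. The upper unit is built as an open-chain aldehyde whose aryl ether oxygen is the future O1, whose formyl carbon is the future C4 and whose two stereocentres are the future C2 and C3. One Lewis-acid operation lets the symmetrical, triply oxygen-activated ring A attack the formyl carbon (closing ring C), ionises the resulting 4-hydroxyflavan to the ring-A-stabilised C4 cation, and lets C6 of an 8-bromo epicatechin gallate capture it trans to the C3 ester. The step exploits the doubly benzylic C4 flanked by phloroglucinol-type ring A and is stereoconvergent at C4.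

Key step: step 9

Remark: flavan numbering is used for both units. In the open-chain intermediates the benzylic carbon is the future C2, the carbinol or ester carbon the future C3, and the vinyl CH (later formyl) carbon the future C4. The 4β linkage is read as 3,4-trans, as drawn in the target SMILES.

**Step 1**
Reactants: 1 3,4-bis(benzyloxy)benzaldehyde; 2 3-(methoxymethoxy)prop-1-ene
Product: 7 (1R,2R)-1-[3,4-bis(benzyloxy)phenyl]-2-(methoxymethoxy)but-3-en-1-ol, via lithiated allyl ether 3 (not isolated), via borate complex 4 (not isolated), via allylborane 5 (not isolated), via borinate ester 6 (not isolated)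
Conditions: 2, s-BuLi, THF, −78 °C; (−)-Ipc2BOMe; BF3·OEt2; then 1, −78 °C; NaOH, H2O2, rt
Reagents that add atoms: none
Why: Brown alkoxyallylboration through a closed chair Zimmerman–Traxler transition state, in which the Z-configured γ-alkoxyallylborane should give the syn (threo) diol mono-ether and the isopinocampheyl groups derived from (+)-α-pinene should direct the allyl unit to the Si face of the aldehyde, setting both the future C2 and C3.

**Step 2**
Reactants: 7 (1R,2R)-1-[3,4-bis(benzyloxy)phenyl]-2-(methoxymethoxy)but-3-en-1-ol; 8 1,3-bis(benzyloxy)-5-bromobenzene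
Product: 9 1,3-bis(benzyloxy)-5-{[(1R,2R)-1-[3,4-bis(benzyloxy)phenyl]-2-(methoxymethoxy)but-3-en-1-yl]oxy}benzene
Conditions: CuI (10 mol %), 3,4,7,8-tetramethyl-1,10-phenanthroline (20 mol %), Cs2CO3, 8 (2 equiv), toluene, 110–130 °C
Reagents that add atoms: none
Why: Ullmann-type copper-catalysed C–O coupling of a secondary alcohol with an aryl bromide makes the ether bond at the aryl carbon, so the benzylic C–O bond is never broken and the future C2 keeps its configuration.

**Step 3**
Reactants: 9 the methoxymethyl-protected aryl ether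
Product: 10 (1R,2R)-1-[3,5-bis(benzyloxy)phenoxy]-1-[3,4-bis(benzyloxy)phenyl]but-3-en-2-ol
Conditions: Me2BBr, CH2Cl2, −78 °C; then aq. NaHCO3
Reagents that add atoms: none
Why: Dimethylboron bromide cleaves the acetal-type methoxymethyl ether at −78 °C, a temperature at which the benzyl ethers and the benzylic aryl ether are expected to survive, and no stereocentre is touched.

**Step 4**
Reactants: 10 (1R,2R)-1-[3,5-bis(benzyloxy)phenoxy]-1-[3,4-bis(benzyloxy)phenyl]but-3-en-2-ol; 11 3,4,5-tris(benzyloxy)benzoic acid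
Product: 12 (1R,2R)-1-[3,5-bis(benzyloxy)phenoxy]-1-[3,4-bis(benzyloxy)phenyl]but-3-en-2-yl 3,4,5-tris(benzyloxy)benzoate
Conditions: DCC, DMAP, CH2Cl2, 0 °C to rt
Reagents that add atoms: none
Why: Steglich esterification acylates the carbinol oxygen without breaking its C–O bond, so the future C3 is retained and the gallate that will later steer the C4 stereochemistry is in place.

**Step 5**
Reactants: 12 the vinyl gallate
Product: 13 (2S,3R)-3-[3,5-bis(benzyloxy)phenoxy]-3-[3,4-bis(benzyloxy)phenyl]-1-oxopropan-2-yl 3,4,5-tris(benzyloxy)benzoate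
Conditions: OsO4 (2 mol %), NaIO4, 2,6-lutidine, 1,4-dioxane/H2O 3:1, rt; used at once
Reagents that add atoms: sodium periodate, [Na+].[O-]I(=O)(=O)=O (terminal oxidant; its oxygen reaches the aldehyde through OsO4)
Why: Lemieux–Johnson oxidative cleavage attacks only the terminal alkene among the electron-rich arenes, and the lutidine buffer should keep the α-acyloxy aldehyde from epimerising or eliminating the β-aryloxy group.

**Step 6**
Reactants: 14 (−)-epicatechin
Product: 15 5,7,3',4'-tetra-O-benzyl-(−)-epicatechin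
Conditions: BnBr, K2CO3, DMF, 0 °C to rt, argon
Reagents that add atoms: benzyl bromide, BrCc1ccccc1
Why: Williamson etherification under carbonate conditions alkylates the four phenols and leaves the much less acidic aliphatic 3-OH free, with C2 and C3 untouched.

**Step 7**
Reactants: 15 5,7,3',4'-tetra-O-benzyl-(−)-epicatechin
Product: 16 8-bromo-5,7,3',4'-tetra-O-benzyl-(−)-epicatechin
Conditions: NBS (1.0 equiv), CH2Cl2, −78 °C to rt
Reagents that add atoms: N-bromosuccinimide, O=C1CCC(=O)N1Br
Why: Electrophilic aromatic bromination of the 5,7-di-O-benzyl ring A should go to C8, the more reactive of its two free carbons, and one equivalent at low temperature should stop at the monobromide, leaving C6 as the only nucleophilic position.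

**Step 8**
Reactants: 16 8-bromo-5,7,3',4'-tetra-O-benzyl-(−)-epicatechin; 11 3,4,5-tris(benzyloxy)benzoic acid
Product: 17 8-bromo-5,7,3',4'-tetra-O-benzyl-(−)-epicatechin 3-O-[3,4,5-tris(benzyloxy)benzoate]
Conditions: DCC, DMAP, CH2Cl2, rt
Reagents that add atoms: none
Why: Steglich esterification of the free 3-OH proceeds with retention, as the C3–O bond is not broken.

**Step 9**
Reactants: 13 the open-chain aldehyde; 17 the 8-bromo lower-unit gallate
Product: 20 per-O-benzylated 8-bromo procyanidin B-5 3,3'-di-O-gallate (upper unit joined 4β to C6 of the lower unit), via 4-hydroxyflavan 18 (not isolated), via flavan-4-yl cation 19 (not isolated)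
Conditions: 17 (3 equiv), BF3·OEt2 (2 equiv), CH2Cl2, −78 to −40 °C, slow addition of 13; Et3N quench; excess 17 recovered
Reagents that add atoms: none
Why: BF3 activates the formyl carbon of 13 and an ortho carbon of the tethered 3,5-bis(benzyloxy)phenoxy ring (each ortho carbon is ortho, ortho and para to three oxygens) attacks it, forming the C4–C4a bond and ring C as the 4-hydroxyflavan 18, which ionises at once to the C4 cation 19 (stabilised by the oxygens at C5, C7 and C8a) that C6 of 17 captures. The closest known reaction types are the intramolecular Friedel–Crafts hydroxyalkylation of aryloxy-tethered aldehydes to chroman-4-ols and the Lewis-acid coupling of 4-oxygenated flavans with flavan nucleophiles, here telescoped as an unsymmetrical double Friedel–Crafts arylation of one aldehyde carbon. Ring C closes 6-exo-trig at the carbonyl carbon, with the attacking arene π bond inside the new ring. The one new stereocentre, C4, is set when 19 is captured: the C3 gallate carbonyl bridges the cation on the face of the C3 oxygen (1,3-dioxolan-2-ylium participation) and the axial C3 ester shields that face, so the arene should enter anti and give the 3,4-trans (4β) product from either C4 epimer of 18, while C2 and C3 are carried over unchanged from 13. The step needs C6 over C8 regioselectivity in 17 (secured by the bromine at C8), a single cyclisation regiochemistry (secured by the symmetry of ring A, whose para carbon cannot reach), and capture by 17 in preference to ring A of another flavan (secured by excess 17 and slow addition of 13). If 17 attacked the aldehyde first, the diarylcarbinol would ionise and close the same C4–C4a bond through a chair in which the C4 aryl avoids the C5 benzyloxy group, leading to the same isomer.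

**Step 10**
Reactants: 20 the protected bromo dimer
Product: 21 procyanidin B-5 3,3'-di-O-gallate
Conditions: H2 (1 atm), Pd(OH)2/C, Et3N (1.5 equiv), THF/MeOH/H2O, rt; filtration, Sephadex LH-20
Reagents that add atoms: none
Why: Catalytic hydrogenolysis should remove all fourteen benzyl ethers and the aryl C–Br bond in one operation, with the amine buffering the HBr so that the acid-labile interflavan bond, the gallate esters and all five stereocentres stay untouched.

**Compound list**

1 | 3,4-bis(benzyloxy)benzaldehyde | O=Cc1ccc(OCc2ccccc2)c(OCc2ccccc2)c1 | starting material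
2 | 3-(methoxymethoxy)prop-1-ene (allyl methoxymethyl ether) | C=CCOCOC | starting material
3 | 1-(methoxymethoxy)allyllithium (Z-configured oxyallyl anion) | C=CC([Li])OCOC | intermediate (not isolated)
4 | lithium [(Z)-3-(methoxymethoxy)allyl](methoxy)diisopinocampheylborate | [Li+].CO[B-](C/C=C\OCOC)([C@@H]1C[C@@H]2C[C@H]([C@H]1C)C2(C)C)[C@@H]1C[C@@H]2C[C@H]([C@H]1C)C2(C)C | intermediate (not isolated)
5 | [(Z)-3-(methoxymethoxy)allyl]diisopinocampheylborane | COCO/C=C\CB([C@@H]1C[C@@H]2C[C@H]([C@H]1C)C2(C)C)[C@@H]1C[C@@H]2C[C@H]([C@H]1C)C2(C)C | intermediate (not isolated)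
6 | diisopinocampheylborinate ester of 7 | C=C[C@@H](OCOC)[C@@H](c1ccc(OCc2ccccc2)c(OCc2ccccc2)c1)OB([C@@H]1C[C@@H]2C[C@H]([C@H]1C)C2(C)C)[C@@H]1C[C@@H]2C[C@H]([C@H]1C)C2(C)C | intermediate (not isolated)
7 | (1R,2R)-1-[3,4-bis(benzyloxy)phenyl]-2-(methoxymethoxy)but-3-en-1-ol | C=C[C@@H](OCOC)[C@@H](c1ccc(OCc2ccccc2)c(OCc2ccccc2)c1)O | intermediate
8 | 1,3-bis(benzyloxy)-5-bromobenzene | Brc1cc(OCc2ccccc2)cc(OCc2ccccc2)c1 | starting material
9 | 1,3-bis(benzyloxy)-5-{[(1R,2R)-1-[3,4-bis(benzyloxy)phenyl]-2-(methoxymethoxy)but-3-en-1-yl]oxy}benzene | C=C[C@@H](OCOC)[C@@H](c1ccc(OCc2ccccc2)c(OCc2ccccc2)c1)Oc1cc(OCc2ccccc2)cc(OCc2ccccc2)c1 | intermediate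
10 | (1R,2R)-1-[3,5-bis(benzyloxy)phenoxy]-1-[3,4-bis(benzyloxy)phenyl]but-3-en-2-ol | C=C[C@@H](O)[C@@H](c1ccc(OCc2ccccc2)c(OCc2ccccc2)c1)Oc1cc(OCc2ccccc2)cc(OCc2ccccc2)c1 | intermediate
11 | 3,4,5-tris(benzyloxy)benzoic acid | OC(=O)c1cc(OCc2ccccc2)c(OCc2ccccc2)c(OCc2ccccc2)c1 | starting material
12 | (1R,2R)-1-[3,5-bis(benzyloxy)phenoxy]-1-[3,4-bis(benzyloxy)phenyl]but-3-en-2-yl 3,4,5-tris(benzyloxy)benzoate | C=C[C@@H](OC(=O)c1cc(OCc2ccccc2)c(OCc2ccccc2)c(OCc2ccccc2)c1)[C@@H](c1ccc(OCc2ccccc2)c(OCc2ccccc2)c1)Oc1cc(OCc2ccccc2)cc(OCc2ccccc2)c1 | intermediate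
13 | (2S,3R)-3-[3,5-bis(benzyloxy)phenoxy]-3-[3,4-bis(benzyloxy)phenyl]-1-oxopropan-2-yl 3,4,5-tris(benzyloxy)benzoate | O=C[C@@H](OC(=O)c1cc(OCc2ccccc2)c(OCc2ccccc2)c(OCc2ccccc2)c1)[C@@H](c1ccc(OCc2ccccc2)c(OCc2ccccc2)c1)Oc1cc(OCc2ccccc2)cc(OCc2ccccc2)c1 | intermediate
14 | (−)-epicatechin, (2R,3R) | O[C@@H]1Cc2c(O)cc(O)cc2O[C@@H]1c1ccc(O)c(O)c1 | starting material
15 | 5,7,3',4'-tetra-O-benzyl-(−)-epicatechin | O[C@@H]1Cc2c(OCc3ccccc3)cc(OCc3ccccc3)cc2O[C@@H]1c1ccc(OCc2ccccc2)c(OCc2ccccc2)c1 | intermediate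
16 | 8-bromo-5,7,3',4'-tetra-O-benzyl-(−)-epicatechin | O[C@@H]1Cc2c(OCc3ccccc3)cc(OCc3ccccc3)c(Br)c2O[C@@H]1c1ccc(OCc2ccccc2)c(OCc2ccccc2)c1 | intermediate
17 | 8-bromo-5,7,3',4'-tetra-O-benzyl-(−)-epicatechin 3-O-[3,4,5-tris(benzyloxy)benzoate] | O=C(O[C@@H]1Cc2c(OCc3ccccc3)cc(OCc3ccccc3)c(Br)c2O[C@@H]1c1ccc(OCc2ccccc2)c(OCc2ccccc2)c1)c1cc(OCc2ccccc2)c(OCc2ccccc2)c(OCc2ccccc2)c1 | intermediate
18 | 4-hydroxyflavan: 5,7,3',4'-tetra-O-benzyl-4-hydroxy-epicatechin 3-O-[3,4,5-tris(benzyloxy)benzoate], C2 and C3 as in 13, both C4 epimers | O=C(O[C@@H]1C(O)c2c(OCc3ccccc3)cc(OCc3ccccc3)cc2O[C@@H]1c1ccc(OCc2ccccc2)c(OCc2ccccc2)c1)c1cc(OCc2ccccc2)c(OCc2ccccc2)c(OCc2ccccc2)c1 | intermediate (not isolated)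
19 | flavan-4-yl cation of 18 (ion pair with hydroxytrifluoroborate) | O=C(O[C@@H]1[CH+]c2c(OCc3ccccc3)cc(OCc3ccccc3)cc2O[C@@H]1c1ccc(OCc2ccccc2)c(OCc2ccccc2)c1)c1cc(OCc2ccccc2)c(OCc2ccccc2)c(OCc2ccccc2)c1 | intermediate (not isolated)
20 | per-O-benzylated 8-bromo procyanidin B-5 3,3'-di-O-gallate: upper 2,3-cis-3,4-trans unit linked C4 (β) to C6 of the 8-bromo lower unit | O=C(O[C@@H]1[C@@H](c2c(OCc4ccccc4)c(Br)c3c(c2OCc4ccccc4)C[C@@H](OC(=O)c2cc(OCc4ccccc4)c(OCc4ccccc4)c(OCc4ccccc4)c2)[C@@H](c2ccc(OCc4ccccc4)c(OCc4ccccc4)c2)O3)c2c(OCc4ccccc4)cc(OCc4ccccc4)cc2O[C@@H]1c1ccc(OCc2ccccc2)c(OCc2ccccc2)c1)c1cc(OCc2ccccc2)c(OCc2ccccc2)c(OCc2ccccc2)c1 | intermediate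
21 | procyanidin B-5 3,3'-di-O-gallate | O=C(O[C@@H]1[C@@H](c2c(O)cc3c(c2O)C[C@@H](OC(=O)c2cc(O)c(O)c(O)c2)[C@@H](c2ccc(O)c(O)c2)O3)c2c(O)cc(O)cc2O[C@@H]1c1ccc(O)c(O)c1)c1cc(O)c(O)c(O)c1 | target

**Totals**

Total step count: 10. Longest linear sequence: 7 steps (steps 1, 2, 3, 4, 5, 9, 10). The lower unit (steps 6–8) is convergent.

**Steps most likely to fail**

1. Step 9. The C4 cation may be captured by ring A of a second flavan molecule (oligomerisation) faster than by the hindered, bromine-deactivated C6 of 17, or the Lewis acid may ionise the open-chain benzylic aryl ether of 13 before ring C closes. Fallback: the two events are separated, setting out from 13. Aldehyde 13 alone is cyclised with camphorsulfonic acid in CH2Cl2/2-ethoxyethanol, where the alcohol in large excess traps the C4 cation after the same C4–C4a closure and should give the isolable 5,7,3',4'-tetra-O-benzyl-4-(2-ethoxyethoxy)epicatechin 3-O-[3,4,5-tris(benzyloxy)benzoate] F1 (both C4 epimers). F1 and 17 are then joined by the usual TMSOTf-promoted interflavan coupling (CH2Cl2, −78 °C), which returns to the route at 20.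

2. Step 2. Alkoxide–copper exchange at the hindered secondary benzylic alcohol may be too slow, so that reduction or homocoupling of 8 consumes the aryl bromide and 7 is recovered. Fallback: the aryl group is delivered by ligand coupling at hypervalent iodine, setting out from 8. Aromatic Finkelstein exchange (NaI, CuI, trans-N,N'-dimethylcyclohexane-1,2-diamine, dioxane, 110 °C) gives 1,3-bis(benzyloxy)-5-iodobenzene F2. One-pot oxidation and ligand exchange (mCPBA, TsOH·H2O, then 1,3,5-trimethoxybenzene, MeCN) gives [3,5-bis(benzyloxy)phenyl](2,4,6-trimethoxyphenyl)iodonium 4-methylbenzenesulfonate F3. The sodium alkoxide of 7 (NaH, toluene, rt) is then O-arylated by F3 without a metal catalyst, the electron-rich trimethoxyphenyl group staying on iodine, and the route is rejoined at 9 with the benzylic configuration retained.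

3. Step 3. The boron Lewis acid may ionise the electron-rich benzylic C–OAr bond (loss of the phenol) in competition with cleavage of the acetal. Fallback: a sequence with no acetal protecting group, setting out from 1 and using 3,5-bis(benzyloxy)phenol as the ring A source. CH2=CHMgBr (THF, 0 °C) gives racemic 1-[3,4-bis(benzyloxy)phenyl]prop-2-en-1-ol F4. Sharpless kinetic resolution (Ti(OiPr)4, L-(+)-diisopropyl tartrate, t-BuOOH, CH2Cl2, −20 °C) should epoxidise the (R)-alcohol to the erythro epoxy alcohol (S)-[3,4-bis(benzyloxy)phenyl][(R)-oxiran-2-yl]methanol F5. Mitsunobu etherification with the phenol (PPh3, DIAD, toluene, 0 °C) inverts the benzylic carbon to the threo epoxy ether (R)-2-{(R)-[3,5-bis(benzyloxy)phenoxy][3,4-bis(benzyloxy)phenyl]methyl}oxirane F6. One-carbon homologation with excess dimethylsulfonium methylide (Me3SI, n-BuLi, THF, −10 °C to rt) opens the epoxide at its CH2 group and eliminates dimethyl sulfide, giving the allylic alcohol and rejoining the route at 10.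

**Further compounds**

F1 | step 9 | 5,7,3',4'-tetra-O-benzyl-4-(2-ethoxyethoxy)epicatechin 3-O-[3,4,5-tris(benzyloxy)benzoate] (both C4 epimers) | O=C(O[C@@H]1C(OCCOCC)c2c(OCc3ccccc3)cc(OCc3ccccc3)cc2O[C@@H]1c1ccc(OCc2ccccc2)c(OCc2ccccc2)c1)c1cc(OCc2ccccc2)c(OCc2ccccc2)c(OCc2ccccc2)c1
F2 | step 2 | 1,3-bis(benzyloxy)-5-iodobenzene | Ic1cc(OCc2ccccc2)cc(OCc2ccccc2)c1
F3 | step 2 | [3,5-bis(benzyloxy)phenyl](2,4,6-trimethoxyphenyl)iodonium 4-methylbenzenesulfonate | COc1cc(OC)c([I+]c2cc(OCc3ccccc3)cc(OCc3ccccc3)c2)c(OC)c1.Cc1ccc(S(=O)(=O)[O-])cc1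
F4 | step 3 | racemic 1-[3,4-bis(benzyloxy)phenyl]prop-2-en-1-ol | C=CC(O)c1ccc(OCc2ccccc2)c(OCc2ccccc2)c1
F5 | step 3 | (S)-[3,4-bis(benzyloxy)phenyl][(R)-oxiran-2-yl]methanol | C1O[C@H]1[C@H](c1ccc(OCc2ccccc2)c(OCc2ccccc2)c1)O
F6 | step 3 | (R)-2-{(R)-[3,5-bis(benzyloxy)phenoxy][3,4-bis(benzyloxy)phenyl]methyl}oxirane | C1O[C@H]1[C@@H](c1ccc(OCc2ccccc2)c(OCc2ccccc2)c1)Oc1cc(OCc2ccccc2)cc(OCc2ccccc2)c1
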